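**Retrosynthetic overview**

1. Numbering is that of the target isochromene: ring B is O-2/C-1/C-8a/C-4a/C-4/C-3, ring A is C-4a/C-5/C-6/C-7/C-8/C-8a. Ring B with its exocyclic C-4a=C-5 bond is a 4-ylidene-4H-pyran, that is, a 2-alkyl-3-methoxy-4-pyranone of the maltol type with C-5 in the place of the carbonyl oxygen; ring B is therefore bought and ring A is the only ring to be made.
2. Key disconnection C-4a=C-5 (ring A, closed last): the pyranone carbonyl of acylpyranone 21 is O-methylated to a 4-methoxypyrylium ion, the C-5 enol of the C-6 ketone adds to that carbon, and methanol is lost.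
3. The C-8 ketone, which makes C-1 a strong acceptor, is unveiled only in the step before the closure; the C-7 butyrate is put on while C-8 is still a silyloxy carbinol.
4. C-7–C-8 bond and C-7 configuration: aldol of the enolate of the (S)-lactic acid/pivalaldehyde dioxolanone with pyranone aldehyde 9. C-5–C-6 bond: LiCH2OCH2OMe on the dioxolanone carbonyl.
5. Aldehyde 9 comes from maltol by O-methylation, side-chain alkylation with 3, then iodination and formylation at pyranone C-5 (the future C-8a).

Key step: step 11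

Remark: C-8 is carried as a mixture of carbinol epimers in 14 to 20 (drawn without configuration) because step 10 turns it into the ketone; the target is taken as the (7R) enantiomer that its SMILES defines.

Abbreviations: Ar = 6-[3-(tert-butyldimethylsilyloxy)propyl]-5-methoxy-4-oxo-4H-pyran-3-yl; TBS = tert-butyldimethylsilyl; TES = triethylsilyl; MOM = methoxymethyl; DMPU = N,N'-dimethylpropyleneurea; PPTS = pyridinium p-toluenesulfonate.

**Route**

Step 1
Reactants: 1 maltol (3-hydroxy-2-methyl-4H-pyran-4-one)
Product: 2 3-methoxy-2-methyl-4H-pyran-4-one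
Conditions: MeI, K2CO3, acetone, reflux
Reagents that add atoms: iodomethane, CI
Why: Williamson O-alkylation of the acidic enolic 3-hydroxyl; MeI is too weak an electrophile to alkylate the pyranone carbonyl oxygen.

Step 2
Reactants: 2 3-methoxy-2-methyl-4H-pyran-4-one; 3 (2-iodoethoxy)(tert-butyl)dimethylsilane
Product: 5 2-[3-(tert-butyldimethylsilyloxy)propyl]-3-methoxy-4H-pyran-4-one, via lithium dienolate 4 (not isolated)
Conditions: LiN(SiMe3)2, THF, −78 °C; then 3, DMPU, −78 → −20 °C
Reagents that add atoms: none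
Why: The 2-methyl group of a 4-pyranone is vinylogously acidic, so lateral deprotonation gives dienolate 4, which is alkylated at its exocyclic carbon by the primary iodide (SN2); DMPU speeds this up so that it outruns E2 loss of HI from 3.

Step 3
Reactants: 5 2-[3-(tert-butyldimethylsilyloxy)propyl]-3-methoxy-4H-pyran-4-one
Product: 6 2-[3-(tert-butyldimethylsilyloxy)propyl]-5-iodo-3-methoxy-4H-pyran-4-one
Conditions: N-iodosuccinimide, CF3CO2H (cat.), MeCN, 0 → 23 °C, dark
Reagents that add atoms: N-iodosuccinimide, O=C1CCC(=O)N1I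
Why: Electrophilic iodination goes to pyranone C-5, the only free carbon that is beta to the ring oxygen and alpha to the carbonyl (the nucleophilic end of the O-1/C-6=C-5 enol ether), whereas C-6 is the electrophilic enone beta-carbon.

Step 4
Reactants: 6 2-[3-(tert-butyldimethylsilyloxy)propyl]-5-iodo-3-methoxy-4H-pyran-4-one
Product: 9 6-[3-(tert-butyldimethylsilyloxy)propyl]-5-methoxy-4-oxo-4H-pyran-3-carbaldehyde, via pyranonylmagnesium chloride 7 (not isolated), via magnesium hemiaminalate 8 (not isolated)
Conditions: iPrMgCl·LiCl, THF, −40 °C; DMF, −40 → 0 °C; aq NH4Cl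
Reagents that add atoms: N,N-dimethylformamide, CN(C)C=O
Why: Iodine–magnesium exchange on an alpha-iodo enone is fast at −40 °C and gives a carbonyl-chelated alkenyl Grignard reagent; formylation with DMF (Bouveault aldehyde synthesis) stops at hemiaminalate 8 until work-up.

Step 5
Reactants: 10 (S)-lactic acid; 11 pivalaldehyde
Product: 12 (2S,5S)-2-tert-butyl-5-methyl-1,3-dioxolan-4-one
Conditions: TsOH·H2O (cat.), H2SO4 (cat.), pentane, reflux, water separator; crystallisation from pentane/Et2O at −78 °C
Reagents that add atoms: none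
Why: Acid-catalysed acetalisation under thermodynamic control favours the cis dioxolanone, which low-temperature crystallisation frees from the trans isomer; the acetal carbon then stores the configuration of the lactate carbon (self-regeneration of stereocentres).

Step 6
Reactants: 12 (2S,5S)-2-tert-butyl-5-methyl-1,3-dioxolan-4-one; 9 6-[3-(tert-butyldimethylsilyloxy)propyl]-5-methoxy-4-oxo-4H-pyran-3-carbaldehyde
Product: 15 (2S,5R)-2-tert-butyl-5-methyl-5-[Ar(triethylsilyloxy)methyl]-1,3-dioxolan-4-one (both C-8 epimers), via lithium enolate 13 (not isolated), via lithium aldolate 14 (not isolated)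
Conditions: LiN(iPr)2, THF, −78 °C; 9, −78 °C; Et3SiOTf, −78 → −40 °C
Reagents that add atoms: triethylsilyl trifluoromethanesulfonate, CC[Si](CC)(CC)OS(=O)(=O)C(F)(F)F
Why: Aldol addition of the planar enolate 13 takes place on the face away from the tert-butyl group, so the carbinol carbon (C-8) replaces the lactate hydrogen with retention and fixes C-7 as needed for the (7R) target; silylating aldolate 14 in the flask stops retro-aldol cleavage and protects O-8.

Step 7
Reactants: 15 (2S,5R)-2-tert-butyl-5-methyl-5-[Ar(triethylsilyloxy)methyl]-1,3-dioxolan-4-one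
Product: 18 (2R)-1-Ar-2-hydroxy-4-(methoxymethoxy)-2-methyl-1-(triethylsilyloxy)butan-3-one, via lithium dienolate 16 (not isolated), via dilithium hemiketal alkoxide 17 (not isolated)
Conditions: LiN(SiMe3)2, THF, −78 °C; LiCH2OCH2OMe (from Bu3SnCH2OCH2OMe, n-BuLi, THF, −78 °C), −78 °C; aq NH4Cl, −78 → 23 °C
Reagents that add atoms: tributyl[(methoxymethoxy)methyl]stannane, CCCC[Sn](CCCC)(CCCC)COCOC
Why: Side-chain deprotonation first turns the pyranone into its unreactive dienolate 16 (the anion type of step 2), so the alpha-alkoxy organolithium from tin–lithium exchange should add only to the acylal-type lactone carbonyl; the five-ring hemiketal alkoxide 17 persists at −78 °C, which blocks a second addition, and on protonation collapses to the C-6 ketone, pivalaldehyde and the free C-7 hydroxyl without touching the stereocentre.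

Step 8
Reactants: 18 (2R)-1-Ar-2-hydroxy-4-(methoxymethoxy)-2-methyl-1-(triethylsilyloxy)butan-3-one
Product: 19 (2R)-1-Ar-4-(methoxymethoxy)-2-methyl-3-oxo-1-(triethylsilyloxy)butan-2-yl butanoate
Conditions: (PrCO)2O, DMAP, Et3N, CH2Cl2, 23 → 40 °C
Reagents that add atoms: butyric anhydride, CCCC(=O)OC(=O)CCC
Why: DMAP-catalysed acyl transfer (Steglich-type) to the tertiary alpha-ketol; C-8 is still sp3 and O-8 silylated here, so neither acyl migration nor conjugate addition of O-7 or C-5 to the pyranone can compete.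

Step 9
Reactants: 19 (2R)-1-Ar-4-(methoxymethoxy)-2-methyl-3-oxo-1-(triethylsilyloxy)butan-2-yl butanoate
Product: 20 (2R)-1-Ar-1-hydroxy-4-(methoxymethoxy)-2-methyl-3-oxobutan-2-yl butanoate
Conditions: PPTS (cat.), MeOH/CH2Cl2, 0 → 23 °C
Reagents that add atoms: none
Why: Acid-catalysed methanolysis cleaves the secondary triethylsilyl ether far faster than the primary TBS ether and leaves the MOM acetal and the ester alone; the alcohol is oxidised at once to forestall butyrate migration from O-7 to O-8.

Step 10
Reactants: 20 (2R)-1-Ar-1-hydroxy-4-(methoxymethoxy)-2-methyl-3-oxobutan-2-yl butanoate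
Product: 21 (2R)-1-Ar-4-(methoxymethoxy)-2-methyl-1,3-dioxobutan-2-yl butanoate (the 5-acyl-3-methoxy-4-pyranone precursor)
Conditions: Dess–Martin periodinane, CH2Cl2, 0 → 23 °C
Reagents that add atoms: none
Why: Dess–Martin oxidation gives the 1,3-diketone under non-basic conditions, so C-5 is not enolised while C-1 has just become doubly activated, and the quaternary C-7 cannot epimerise.

Step 11
Reactants: 21 (2R)-1-Ar-4-(methoxymethoxy)-2-methyl-1,3-dioxobutan-2-yl butanoate
Product: 24 (7R)-7-butanoyloxy-3-[3-(tert-butyldimethylsilyloxy)propyl]-4-methoxy-5-(methoxymethoxy)-7-methyl-6H-isochromene-6,8(7H)-dione, via methoxypyrylium triflate 22 (not isolated), via 4a-methoxy adduct 23 (not isolated)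
Conditions: MeOTf, 2,6-di-tert-butyl-4-methylpyridine, CH2Cl2, 0 → 23 °C; then 2,6-lutidine, 23 → 40 °C
Reagents that add atoms: none
Why: Proposed new method: MeOTf alkylates the most basic oxygen of 21, the pyranone carbonyl, to give the 3,4-dimethoxypyrylium salt 22; 2,6-lutidine then relays protons so that the neutral enol of the C-6 ketone (the only enol possible, since C-7 is quaternary and C-8 has no alpha hydrogen) adds through C-5 to pyrylium C-4 (the future C-4a), and adduct 23 ionises again at C-4a with loss of methanol and gives up its C-5 proton to form the C-4a=C-5 bond. The closest known reaction is the Knoevenagel-type condensation of O-alkylated 4-pyranones (4-alkoxypyrylium salts) with active methylene compounds to 4-ylidene-4H-pyrans, which has not been run with a simple alkoxy ketone or as a ring closure. Ring A closes in a six-membered mode that is exo to the C-4a=O+Me bond (6-exo-trig); no stereocentre is formed and C-7 keeps its configuration. The selectivity to be won is C-4a against the unsubstituted pyrylium C-1, which C-5 reaches through an equally six-membered closure and which is normally the faster site of 4-alkoxypyrylium ions. It rests on reversibility: only the C-4a adduct has a leaving group, whereas the C-1 adduct is an aldol-type beta-alkoxy ketone adduct of a well-stabilised cation and should revert under the weakly acidic pyridinium buffer; a hindered pyridine base in place of a trialkylamine avoids E1cB opening of that adduct and deprotonation of the pyrylium side chain to the anhydro base. The push-pull 4-ylidene-4H-pyran 24 is the thermodynamic sink.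

Step 12
Reactants: 24 (7R)-7-butanoyloxy-3-[3-(tert-butyldimethylsilyloxy)propyl]-4-methoxy-5-(methoxymethoxy)-7-methyl-6H-isochromene-6,8(7H)-dione
Product: 25 (7R)-7-butanoyloxy-5-hydroxy-3-(3-hydroxypropyl)-4-methoxy-7-methyl-6H-isochromene-6,8(7H)-dione (CNP0439446.1)
Conditions: CF3CO2H/H2O (9:1), CH2Cl2, 0 → 23 °C; aq NaHCO3 work-up
Reagents that add atoms: none
Why: Aqueous acid hydrolyses the primary silyl ether and the MOM acetal on the acidic C-5 enol oxygen (an acetal of a vinylogous acid, far more labile than an alkyl MOM ether), while the tertiary butyrate survives and the 4-ylidene-4H-pyran is only protonated reversibly at C-5.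

**Compound list**

1 | maltol (3-hydroxy-2-methyl-4H-pyran-4-one) | CC1=C(O)C(=O)C=CO1 | starting material
2 | 3-methoxy-2-methyl-4H-pyran-4-one | CC1=C(OC)C(=O)C=CO1 | intermediate
3 | (2-iodoethoxy)(tert-butyl)dimethylsilane | ICCO[Si](C)(C)C(C)(C)C | starting material
4 | lithium 3-methoxy-2-methylidene-2H-pyran-4-olate (dienolate of 2, not isolated) | [Li+].C=C1OC=CC([O-])=C1OC | intermediate
5 | 2-[3-(tert-butyldimethylsilyloxy)propyl]-3-methoxy-4H-pyran-4-one | COC1=C(CCCO[Si](C)(C)C(C)(C)C)OC=CC1=O | intermediate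
6 | 2-[3-(tert-butyldimethylsilyloxy)propyl]-5-iodo-3-methoxy-4H-pyran-4-one | COC1=C(CCCO[Si](C)(C)C(C)(C)C)OC=C(I)C1=O | intermediate
7 | Ar-magnesium chloride (pyranonylmagnesium chloride, not isolated) | COC1=C(CCCO[Si](C)(C)C(C)(C)C)OC=C([Mg]Cl)C1=O | intermediate
8 | chloromagnesium alkoxide of the DMF adduct of 7 (hemiaminalate, not isolated) | COC1=C(CCCO[Si](C)(C)C(C)(C)C)OC=C(C(O[Mg]Cl)N(C)C)C1=O | intermediate
9 | 6-[3-(tert-butyldimethylsilyloxy)propyl]-5-methoxy-4-oxo-4H-pyran-3-carbaldehyde | COC1=C(CCCO[Si](C)(C)C(C)(C)C)OC=C(C=O)C1=O | intermediate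
10 | (S)-lactic acid | C[C@H](O)C(=O)O | starting material
11 | pivalaldehyde | CC(C)(C)C=O | starting material
12 | (2S,5S)-2-tert-butyl-5-methyl-1,3-dioxolan-4-one | C[C@@H]1O[C@H](C(C)(C)C)OC1=O | intermediate
13 | lithium enolate of 12 (not isolated) | [Li+].CC1=C([O-])O[C@@H](C(C)(C)C)O1 | intermediate
14 | lithium aldolate from 13 and 9 (C-8 epimers, not isolated) | [Li+].COC1=C(CCCO[Si](C)(C)C(C)(C)C)OC=C(C1=O)C([O-])[C@@]2(C)O[C@H](C(C)(C)C)OC2=O | intermediate
15 | (2S,5R)-2-tert-butyl-5-methyl-5-[Ar(triethylsilyloxy)methyl]-1,3-dioxolan-4-one (C-8 epimers) | COC1=C(CCCO[Si](C)(C)C(C)(C)C)OC=C(C1=O)C(O[Si](CC)(CC)CC)[C@@]2(C)O[C@H](C(C)(C)C)OC2=O | intermediate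
16 | lithium dienolate of 15 (pyranone deprotonated at the side-chain CH2, not isolated) | [Li+].COC1=C([O-])C(C(O[Si](CC)(CC)CC)[C@@]2(C)O[C@H](C(C)(C)C)OC2=O)=COC1=CCCO[Si](C)(C)C(C)(C)C | intermediate
17 | dilithium salt of the dienolate hemiketal alkoxide (adduct of LiCH2OCH2OMe, not isolated) | [Li+].[Li+].COC1=C([O-])C(C(O[Si](CC)(CC)CC)[C@@]2(C)O[C@H](C(C)(C)C)OC2([O-])COCOC)=COC1=CCCO[Si](C)(C)C(C)(C)C | intermediate
18 | (2R)-1-Ar-2-hydroxy-4-(methoxymethoxy)-2-methyl-1-(triethylsilyloxy)butan-3-one | COC1=C(CCCO[Si](C)(C)C(C)(C)C)OC=C(C1=O)C(O[Si](CC)(CC)CC)[C@@](C)(O)C(=O)COCOC | intermediate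
19 | (2R)-1-Ar-4-(methoxymethoxy)-2-methyl-3-oxo-1-(triethylsilyloxy)butan-2-yl butanoate | COC1=C(CCCO[Si](C)(C)C(C)(C)C)OC=C(C1=O)C(O[Si](CC)(CC)CC)[C@@](C)(OC(=O)CCC)C(=O)COCOC | intermediate
20 | (2R)-1-Ar-1-hydroxy-4-(methoxymethoxy)-2-methyl-3-oxobutan-2-yl butanoate | COC1=C(CCCO[Si](C)(C)C(C)(C)C)OC=C(C1=O)C(O)[C@@](C)(OC(=O)CCC)C(=O)COCOC | intermediate
21 | (2R)-1-Ar-4-(methoxymethoxy)-2-methyl-1,3-dioxobutan-2-yl butanoate (key-step precursor) | COC1=C(CCCO[Si](C)(C)C(C)(C)C)OC=C(C1=O)C(=O)[C@@](C)(OC(=O)CCC)C(=O)COCOC | intermediate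
22 | 3,4-dimethoxypyrylium triflate of 21 (not isolated) | COc1c(CCCO[Si](C)(C)C(C)(C)C)[o+]cc(C(=O)[C@@](C)(OC(=O)CCC)C(=O)COCOC)c1OC.[O-]S(=O)(=O)C(F)(F)F | intermediate
23 | 4a-methoxy-4a,5-dihydro adduct (ring A closed, methanol not yet lost, not isolated) | CCCC(=O)O[C@]1(C)C(=O)C2=COC(CCCO[Si](C)(C)C(C)(C)C)=C(OC)C2(OC)C(OCOC)C1=O | intermediate
24 | (7R)-7-butanoyloxy-3-[3-(tert-butyldimethylsilyloxy)propyl]-4-methoxy-5-(methoxymethoxy)-7-methyl-6H-isochromene-6,8(7H)-dione (protected target) | CCCC(=O)O[C@]1(C)C(=O)C2=COC(CCCO[Si](C)(C)C(C)(C)C)=C(OC)C2=C(OCOC)C1=O | intermediate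
25 | (7R)-7-butanoyloxy-5-hydroxy-3-(3-hydroxypropyl)-4-methoxy-7-methyl-6H-isochromene-6,8(7H)-dione (CNP0439446.1) | CCCC(=O)O[C@]1(C)C(=O)C2=COC(CCCO)=C(OC)C2=C(O)C1=O | target

**Step count and risks**

Total steps: 12. Longest linear sequence: 11 (steps 1 to 4 and 6 to 12, from maltol); step 5 is a one-step branch.

Steps most likely to fail:

1. Step 11. C-5 may add faster to the unsubstituted pyrylium C-1, and that adduct may be opened by elimination before it can revert; or the neutral enol may be too weak a nucleophile for the dimethoxypyrylium ion.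
 - Fallback, from 18 back to 24: the C-4a–C-5 bond is made by aldol addition to the neutral pyranone while C-8 is still a silyloxy carbinol, so that C-1 is not an activated acceptor.
 - Ketol 18 with LiN(SiMe3)2 (2.2 equiv, THF, −78 °C) gives the alkoxide enolate, whose C-5 adds to the pyranone carbonyl. 1,2-Addition of lithium enolates to 4-pyranones followed by acid dehydration is the established way to 4-ylidene-4H-pyrans.
 - Camphorsulfonic acid on work-up dehydrates the 4-hydroxy-4H-pyran to the bicyclic (7R)-7-hydroxy-8-(triethylsilyloxy)-7,8-dihydro-6H-isochromen-6-one F1.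
 - HF·pyridine/pyridine in THF removes the triethylsilyl group to give the 7,8-diol F2.
 - MnO2 oxidises the allylic C-8 alcohol to the 7-hydroxy-6,8-dione F3.
 - Butyric anhydride/DMAP acylates the tertiary alcohol between the two ketones and gives 24.

2. Step 7. The organolithium may add to the pyranone (carbonyl or C-1) in competition with the lactone carbonyl, or alkoxide 17 may collapse before the quench and take up a second equivalent.
 - Fallback, from 12 back to 20: the organolithium is used before any pyranone is present.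
 - Enolate 13 is alkylated with benzyl chloromethyl ether (same facial rule, CH2OBn being the future C-8) to give (2S,5R)-5-(benzyloxymethyl)-2-tert-butyl-5-methyl-1,3-dioxolan-4-one F4.
 - LiCH2OCH2OMe at −78 °C opens it to the tertiary ketol F5.
 - Butyric anhydride/DMAP gives the butyrate F6.
 - H2 over Pd/C (palladium on carbon) in EtOAc removes the benzyl group to give the primary alcohol F7, which is oxidised without delay with Dess–Martin periodinane to the aldehyde F8.
 - Magnesium reagent 7, made from 6 as in step 4, adds to the aldehyde at −78 °C and, after a cold quench, gives 20.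
 - Steps 6 to 9 and the DMF quench of step 4 then fall away.

3. Step 8. Acylation of the crowded tertiary hydroxyl next to the silyloxy carbinol may stall, and forcing may bring on alpha-ketol rearrangement or silyl migration.
 - Fallback, from 18 back to 21: the ester is put on after the C-8 ketone is in place, when the hydroxyl sits between two carbonyl groups and is both less hindered and more acidic.
 - PPTS in MeOH removes the triethylsilyl group from 18 to give the diol F9.
 - Dess–Martin periodinane oxidises only the secondary alcohol and gives the hydroxy diketone F10.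
 - Butyric anhydride with DMAP at 0 °C, kept short because the free hydroxy diketone can cyclise onto C-1, gives 21.

**Further compounds**

F1 | step 11 | (7R)-3-[3-(tert-butyldimethylsilyloxy)propyl]-7-hydroxy-4-methoxy-5-(methoxymethoxy)-7-methyl-8-(triethylsilyloxy)-7,8-dihydro-6H-isochromen-6-one | C[C@@]1(O)C(O[Si](CC)(CC)CC)C2=COC(CCCO[Si](C)(C)C(C)(C)C)=C(OC)C2=C(OCOC)C1=O
F2 | step 11 | (7R)-3-[3-(tert-butyldimethylsilyloxy)propyl]-7,8-dihydroxy-4-methoxy-5-(methoxymethoxy)-7-methyl-7,8-dihydro-6H-isochromen-6-one | C[C@@]1(O)C(O)C2=COC(CCCO[Si](C)(C)C(C)(C)C)=C(OC)C2=C(OCOC)C1=O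
F3 | step 11 | (7R)-3-[3-(tert-butyldimethylsilyloxy)propyl]-7-hydroxy-4-methoxy-5-(methoxymethoxy)-7-methyl-6H-isochromene-6,8(7H)-dione | C[C@@]1(O)C(=O)C2=COC(CCCO[Si](C)(C)C(C)(C)C)=C(OC)C2=C(OCOC)C1=O
F4 | step 7 | (2S,5R)-5-(benzyloxymethyl)-2-tert-butyl-5-methyl-1,3-dioxolan-4-one | C[C@]1(COCc2ccccc2)O[C@H](C(C)(C)C)OC1=O
F5 | step 7 | (2R)-1-(benzyloxy)-2-hydroxy-4-(methoxymethoxy)-2-methylbutan-3-one | C[C@@](O)(COCc1ccccc1)C(=O)COCOC
F6 | step 7 | (2R)-1-(benzyloxy)-4-(methoxymethoxy)-2-methyl-3-oxobutan-2-yl butanoate | C[C@@](OC(=O)CCC)(COCc1ccccc1)C(=O)COCOC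
F7 | step 7 | (2R)-1-hydroxy-4-(methoxymethoxy)-2-methyl-3-oxobutan-2-yl butanoate | C[C@@](OC(=O)CCC)(CO)C(=O)COCOC
F8 | step 7 | (2R)-4-(methoxymethoxy)-2-methyl-1,3-dioxobutan-2-yl butanoate | C[C@@](OC(=O)CCC)(C=O)C(=O)COCOC
F9 | step 8 | (2R)-1-Ar-1,2-dihydroxy-4-(methoxymethoxy)-2-methylbutan-3-one | COC1=C(CCCO[Si](C)(C)C(C)(C)C)OC=C(C1=O)C(O)[C@@](C)(O)C(=O)COCOC
F10 | step 8 | (2R)-1-Ar-2-hydroxy-4-(methoxymethoxy)-2-methylbutane-1,3-dione | COC1=C(CCCO[Si](C)(C)C(C)(C)C)OC=C(C1=O)C(=O)[C@@](C)(O)C(=O)COCOC
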